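**Retrosynthetic overview**

1. Target 9 ⇒ triprenyl dienone 7 by a retro oxa-6π electrocyclization and dehydrogenation. The O1–C2 bond of pyran ring B, O–C(CH3)2, is formed last.
2. 7 ⇒ 2,4,6-trihydroxybenzophenone 3 and three prenyl bromide 4, by threefold C-prenylation that dearomatizes ring A and sets the gem-diprenyl carbon.
3. 3 ⇒ phloroglucinol 1 and benzoyl chloride 2 (Friedel–Crafts acylation).
4. Ring order: aromatic ring A is bought, dearomatized to the cyclohexadienone in step 2, and pyran ring B is closed in step 3.
5. Enabling feature (ring A of 7 numbered C1 carbonyl, C2 benzoyl, C3 enol, C4 gem-diprenyl, C5 enol, C6 lone prenyl): the C6 prenyl CH2 sits on an enol carbon between the C1 and C5 oxygens, so it is a hydride donor. Once oxidized, O=C5–C6=CH–CH=C(CH3)2 is a 1-oxatriene poised to close on the C5 oxygen next to quaternary C4.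

Key step: step 3

Remark on the chemistry: compounds 7, 8 and 9 are enolized β-triketones. Each is drawn as one tautomer, the tautomers are assumed to interconvert rapidly, and the target has no stereocenter.

**Route**

Step 1
Reactants: 1 phloroglucinol (anhydrous); 2 benzoyl chloride
Product: 3 2,4,6-trihydroxybenzophenone
Conditions: AlCl3 (3.5 equiv), PhNO2, 80 °C; then ice, aq HCl
Reagents that add atoms: benzoyl chloride, O=C(Cl)c1ccccc1
Why: Friedel–Crafts acylation of the threefold-symmetric, strongly activated phloroglucinol should stop at the mono-ketone because the aluminium-chelated aryl ketone is deactivated, and any O-benzoate formed first should be carried to the C-acyl product by Fries rearrangement under the same conditions; no stereocenter is formed.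

Step 2
Reactants: 3 2,4,6-trihydroxybenzophenone; 4 prenyl bromide
Product: 7 2-benzoyl-3,5-dihydroxy-4,4,6-tris(3-methylbut-2-enyl)cyclohexa-2,5-dien-1-one (triprenyl dienone; benzoyl analogue of lupulone), via 3-prenyl-2,4,6-trihydroxybenzophenone 5 (not isolated), via 3,5-diprenyl-2,4,6-trihydroxybenzophenone 6 (not isolated)
Conditions: prenyl bromide (3.2 equiv), 10% aq KOH, 0 °C, N2; then aq HCl; product kept under N2
Reagents that add atoms: prenyl bromide (1-bromo-3-methylbut-2-ene), CC(C)=CCBr
Why: Alkylative dearomatization by threefold C-prenylation of an acylphloroglucinolate: in water the oxygens are solvated so the soft allylic bromide should be taken up at carbon, first at the two free ring carbons and then a second time at one of these equivalent carbons rather than at the benzoyl-bearing carbon, which gives the gem-diprenyl cyclohexadienone of the hop β-acid type; the new quaternary carbon carries two identical prenyl groups and is not a stereocenter.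

Step 3
Reactants: 7 triprenyl dienone
Product: 9 6-benzoyl-7-hydroxy-2,2-dimethyl-8,8-bis(3-methylbut-2-enyl)-2H-chromen-5(8H)-one (target), via alkylidene trione 8 (not isolated)
Conditions: DDQ (1.1 equiv), PhMe (0.02 M), N2, rt, then 60 °C
Reagents that add atoms: none
Why: DDQ should abstract hydride from the allylic CH2 of the lone C6 prenyl group, and loss of the enol proton then gives the 6-(3-methylbut-2-enylidene) trione 8, a 1-oxatriene O=C5–C6=CH–CH=C(CH3)2 that closes thermally by a disrotatory oxa-6π electrocyclization and so forms the O–C(CH3)2 bond. The closest known reaction type is the DDQ dehydrogenative cyclization of C-prenyl vinylogous acids and ortho-prenylphenols to 2,2-dimethyl-2H-pyrans, for example of 2-hydroxy-3-prenyl-1,4-naphthoquinone to its dimethylpyran. Pyran ring B closes in a 6π electrocyclic mode (formally 6-endo), and no stereocenter arises because C2 of the pyran carries two methyl groups and C8 two prenyl groups. The step needs site selectivity among three prenyl groups and regioselectivity between the C5 and C1 oxygens that flank C6: the first is secured because only the C6 prenyl CH2 is attached to an enol carbon, while the two prenyl groups on sp3 C4 cannot give an oxygen-stabilized cation; the second because the closure is reversible in this non-aromatic 2H-pyran, and closure on the C5 oxygen (next to the quaternary carbon, outside the benzoyl chelate) keeps the hydrogen-bonded 2-benzoyl-1,3-dione enol intact within a cross-conjugated 3,5-dioxygenated cyclohexa-2,5-dienone. Warming to 60 °C should let any isomer closed on the C1 oxygen reopen to 8 and drain to 9.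

**Compound list**

1 | phloroglucinol (benzene-1,3,5-triol) | Oc1cc(O)cc(O)c1 | starting material
2 | benzoyl chloride | O=C(Cl)c1ccccc1 | starting material
3 | 2,4,6-trihydroxybenzophenone | O=C(c1ccccc1)c1c(O)cc(O)cc1O | intermediate
4 | prenyl bromide (1-bromo-3-methylbut-2-ene) | CC(C)=CCBr | starting material
5 | 3-prenyl-2,4,6-trihydroxybenzophenone (not isolated) | CC(C)=CCc1c(O)cc(O)c(C(=O)c2ccccc2)c1O | intermediate
6 | 3,5-diprenyl-2,4,6-trihydroxybenzophenone (not isolated) | CC(C)=CCc1c(O)c(CC=C(C)C)c(O)c(C(=O)c2ccccc2)c1O | intermediate
7 | 2-benzoyl-3,5-dihydroxy-4,4,6-tris(3-methylbut-2-enyl)cyclohexa-2,5-dien-1-one (triprenyl dienone) | O=C1C(C(=O)c2ccccc2)=C(O)C(CC=C(C)C)(CC=C(C)C)C(O)=C1CC=C(C)C | intermediate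
8 | 2-benzoyl-3-hydroxy-4,4-bis(3-methylbut-2-enyl)-6-(3-methylbut-2-enylidene)cyclohex-2-ene-1,5-dione (alkylidene trione, either alkylidene geometry, not isolated) | CC(C)=CC=C1C(=O)C(C(=O)c2ccccc2)=C(O)C(CC=C(C)C)(CC=C(C)C)C1=O | intermediate
9 | 6-benzoyl-7-hydroxy-2,2-dimethyl-8,8-bis(3-methylbut-2-enyl)-2H-chromen-5(8H)-one | CC(C)=CCC1(CC=C(C)C)C(O)=C(C(=O)c2ccccc2)C(=O)C2=C1OC(C)(C)C=C2 | target

**Summary**

Total step count: 3. Longest linear sequence: 3 steps, from phloroglucinol 1.

Steps most likely to fail, riskiest first:

Step 3. The oxatriene may close on the C1 oxygen faster than the two pyrans equilibrate, or it may be consumed by hetero-Diels–Alder dimerization or a second oxidation before it closes. The fallback sets out from compound 3 and comes back at compound 9: the pyran is built on the still aromatic ring and the dearomatization is moved to the end. Compound 3 would be alkylated at its non-chelated para hydroxyl with 3-chloro-3-methylbut-1-yne (K2CO3, KI, CuI cat., acetone, reflux) to give the aryl 1,1-dimethylpropargyl ether F1. Heating F1 (N,N-diethylaniline, 150 °C) should bring about the propargyl Claisen rearrangement, 1,5-hydrogen shift and oxa-6π closure to 6-benzoyl-5,7-dihydroxy-2,2-dimethyl-2H-chromene F2. The two ortho carbons of F1 are equivalent, and the ortho hydroxyls should stay chelated to the benzoyl group so that the ether oxygen becomes the ring oxygen. Twofold C-prenylation of F2 at C8, its only unsubstituted ring carbon (prenyl bromide, 10% aq KOH, 0 °C), should then dearomatize ring A and give 9.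

Step 2. O-alkylation and incomplete or excessive alkylation may compete, so that the triprenyl dienone is only one component of a mixture, and 7 may be oxidized by air during work-up. The fallback sets out from compound 3 and comes back at compound 7: the alkylation is split in two and the dearomatizing event is changed from a direct displacement to a Tsuji–Trost allylation. With 2.1 equiv of prenyl bromide in aq KOH at 0 °C the aromatic diprenyl compound 6 would be isolated. The third prenyl group would then be delivered with Pd(PPh3)4 (cat.) and tert-butyl 3-methylbut-2-enyl carbonate in THF at rt, where the soft enolate carbon should attack the less hindered terminus of the π-prenyl palladium intermediate to give 7. This fallback makes no compound outside the list (F0).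

Step 1. O-benzoylation without complete Fries rearrangement, a second acylation, and loss of material on removal of nitrobenzene may lower the throughput. The fallback sets out from compound 1 and comes back at compound 3, using a Houben–Hoesch acylation in place of the acid chloride. Phloroglucinol and benzonitrile with ZnCl2 and HCl gas in Et2O at 0 °C should deposit the 2,4,6-trihydroxybenzophenone iminium chloride F3, whose hydrolysis in boiling water should give 3.

**Further compounds**

F1 | step 3 | (2,6-dihydroxy-4-(2-methylbut-3-yn-2-yloxy)phenyl)(phenyl)methanone | C#CC(C)(C)Oc1cc(O)c(C(=O)c2ccccc2)c(O)c1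
F2 | step 3 | (5,7-dihydroxy-2,2-dimethyl-2H-chromen-6-yl)(phenyl)methanone | CC1(C)C=Cc2c(O)c(C(=O)c3ccccc3)c(O)cc2O1
F0 | step 2 | none | none
F3 | step 1 | 2,4,6-trihydroxybenzophenone iminium chloride | [NH2+]=C(c1ccccc1)c1c(O)cc(O)cc1O.[Cl-]
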